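The earlier runs and the new flask are calculated for substances that don't exist; the scatter is artificial.

The product, Z and L together, tells us how much of Q and J has gone, and we take one G for each product formed.

| flask | Q | J | G | E | remark | time |
|---|---|---|---|---|---|---|
| north | 0.22 M | 0.22 M | 2.2 equiv | 7.5 mol% | run made earlier |  |
| south-east | 0.22 M | 0.22 M | 2.2 equiv | 11 mol% | run made earlier |  |
| west | 0.11 M | 0.11 M | 2.2 equiv | 15 mol% | run made earlier |  |
| flask | 0.22 M | 0.22 M | 2.20 equiv | 15 mol% |  | 8.0 h |
- north (time / h: Z / %, L / %): 0.417: 13, 5; 0.667: 20, 7; 1.33: 30, 16; 2.50: 32, 24; 5.00: 39, 35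
- south-east (time / h: Z / %, L / %): 0.417: 18, 9; 1.33: 33, 20; 2.00: 34, 23; 3.00: 40, 29; 5.00: 43, 35
- west (time / h: Z / %, L / %): 0.417: 5, 2; 1.33: 20, 11; 2.00: 20, 14; 3.00: 27, 18; 5.00: 32, 26

(each reading ± 1.5 percentage points)
- E is single-handed; Q and J are mirror images of each other, charged as a racemate, each of them at the stated concentration
- what was read earlier has a scatter of 1.5 percentage points, one standard deviation
- an excess is the difference of the two amounts in percent of their sum
- an excess is below zero if the other one leads
* excess of Z over L in the product at 25 min
* excess of Z over L in the product at 8.0 h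
* part of the Q and J charged together that has reacted at 8.0 h

We turn the settings one at a time. Raising E from north to south-east should, on paper, multiply the early product by 1.47, and the readings at 0.417 h give 1.50; but at 5.00 h the two runs stand at 74.0% and 78.0%, so the gain has shrunk. Lowering the concentration should slow the reaction, and west, at half the concentration of south-east but with more E, reads 58.0% at 5.00 h, less than south-east, though with two settings changed these readings cannot separate their effects. G stands at 2.2 equiv in each of the runs, so we reckon with the ceiling, the amount of product, in percent of the Q and J together charged, that the charge of G can pay for, here 110%, and with the part of G that is left in reserve: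

reserve of G = 1 − reacted / ceiling

Time comes last. The south-east readings show Q and J going at about 0.171 h⁻¹ between 3.00 h and 5.00 h, with a mean reserve of about 33.2%. We take that rate to follow the reserve and carry it on to 8.0 h:

first round, rate unchanged: reacted 86.8%

second round, mean reserve now 25.1%: reacted 85.1%

The flask carries more E than south-east, so we place it somewhat above that figure.

The forecast, which sees “a selective catalysed path that dies within 1–2 h”, gives 38% at 25 min, 4.5% at 8.0 h and 88% reacted, above our figure.

The flask gives 39.8%, 2.55% and 87.6%, and each of the forecast's numbers stands within its margin.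

    G + E + J → E + L (k = 0.0110 M⁻² s⁻¹)
    2 E ⇌ X (K = 84.0 M⁻¹, k = 0.00100 M⁻¹ s⁻¹)
    G + E + Q → E + Z (k = 0.0310 M⁻² s⁻¹)
    E ⇌ D (K = 0.660, k = 5.60 × 10⁻⁶ s⁻¹)
    Q ⇌ J (k = 0.00160 s⁻¹)
    Z ⇌ L (k = 7.50 × 10⁻⁵ s⁻¹)

This flask's excess falls from 34.9% at 0.800 h to 2.55% at 8.0 h, when Q and J still stand at 6.17% and 6.22% of the two together charged. The ceiling puts the reserve of G in this flask at 20.4% of its charge, so G has not run out here.

With 0.550 equiv of G, the ceiling falls to 27.5%, and G is the limiting reagent there; that neighbour reaches 27.0% with 1.97% of its G left.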